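**Plan**
- Cuts: the quinone goes back to a 1,4-dimethoxynaphthalene and C1–OH to C1–OTBS. Then C1–C2 and C2–C3 of ring A are cut (the ester carbon C2 is excised), then the C4–O(naphthyl) bond, and last the C3–CH2(prenyl) bond.
- Enabling feature: in ring A the ester carbon C2 lies between oxygenated C1 and prenylated C3, and C4 bears the aryloxy group. Without C2, ring A is a 1H-indene whose C=C is a silyl enol ether. Its sp3 carbon carries OAr and the one hydrogen that must leave on aromatisation.
- Forward: 1-indanone supplies the benzo ring and the five-membered ring. Prenyl (Stille), naphthyloxy (oxa-Michael) and silyl (soft enolisation) are added, and a one-carbon insertion enlarges the five-membered ring to aromatic ring A.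
- The second naphthalene is bought as 1,4-dimethoxynaphthalene and hydroxylated at C2. Its quinone is unveiled oxidatively after the key step, and desilylation ends the route.
- Stereochemistry: the target has no stereocentre and no stereogenic alkene. The centres of 2, 10, 11 and 15 are transient, carried racemic, and erased by step 8 at the latest.

Key step: step 8

Remark: 4, 6 and 12 are taken as catalogue chemicals. Methyl diazoacetate 13 is hazardous to ship and store, so it is made and handled only in solution.

Step 1
Reactants: 1 1-indanone
Product: 3 2-bromo-1H-inden-1-one, via trans-2,3-dibromoindan-1-one 2 (not isolated)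
Conditions: NBS (2.1 equiv), AIBN (5 mol %), PhCF3, reflux; then Et3N (1.5 equiv), 0 °C
Reagents that add atoms: N-bromosuccinimide, O=C1CCC(=O)N1Br
Why: Wohl–Ziegler bromination at benzylic C3, loss of HBr and addition of the bromine thereby released load C2 and C3 with bromine, and Et3N then removes the acidic C2–H with expulsion of the benzylic bromide (E1cB dehydrobromination), a known one-flask entry to 2-bromoindenone that fixes the ring alkene at C2=C3 before a side chain with competing allylic hydrogens is present.

Step 2
Reactants: 3 2-bromo-1H-inden-1-one; 4 tributyl(3-methylbut-2-enyl)stannane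
Product: 5 2-(3-methylbut-2-enyl)-1H-inden-1-one
Conditions: Pd2(dba)3 (2.5 mol %), AsPh3 (10 mol %), CuI (10 mol %), NMP, rt to 40 °C, dark; aq KF work-up
Reagents that add atoms: none
Why: Stille coupling of an α-bromoenone, in which zerovalent palladium inserts into the activated C2–Br bond, the prenylstannane transmetalates and reductive elimination at the less hindered allyl terminus should give the linear prenyl group under neutral conditions that neither move the skipped diene into conjugation nor dimerise the indenone.

Step 3
Reactants: 6 1,4-dimethoxynaphthalene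
Product: 9 1,4-dimethoxynaphthalen-2-ol, via 2-lithio-1,4-dimethoxynaphthalene 7 (not isolated), via dimethyl arylboronate 8 (not isolated)
Conditions: n-BuLi, TMEDA, THF, 0 °C to rt; B(OMe)3, −78 °C to rt; AcOH, 30 % H2O2, 0 °C
Reagents that add atoms: n-butyllithium, [Li]CCCC (lithium of 7); trimethyl borate, COB(OC)OC (boron and methoxy groups of 8); hydrogen peroxide, OO (hydroxyl oxygen of 9)
Why: Directed ortho-metalation, borylation and peroxide oxidation (1,2-shift of the aryl group from boron to oxygen) form a standard arene-to-phenol sequence, since n-BuLi/TMEDA lithiates 1-methoxynaphthalenes next to the methoxy group and not at the peri position, and the two ortho sites of 6 are equivalent.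

Step 4
Reactants: 5 2-(3-methylbut-2-enyl)-1H-inden-1-one; 9 1,4-dimethoxynaphthalen-2-ol
Product: 10 trans-3-[(1,4-dimethoxynaphthalen-2-yl)oxy]-2-(3-methylbut-2-enyl)indan-1-one, racemic (2RS,3RS)
Conditions: 5 (1.2 equiv), Cs2CO3 (10 mol %), MeCN, 0 °C, argon, dark; AcOH quench
Reagents that add atoms: none
Why: Base-catalysed oxa-Michael addition should succeed because the strained cross-conjugated indenone is a much better acceptor than an ordinary 2-alkylenone, the naphtholate reacts at oxygen because its C1 is blocked by OMe, a catalytic weak base in the cold spares the doubly allylic CH2, and protonation of the enolate sets the trans relation of two centres that are both erased later.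

Step 5
Reactants: 10 trans-3-[(1,4-dimethoxynaphthalen-2-yl)oxy]-2-(3-methylbut-2-enyl)indan-1-one
Product: 11 tert-butyl({1-[(1,4-dimethoxynaphthalen-2-yl)oxy]-2-(3-methylbut-2-enyl)-1H-inden-3-yl}oxy)dimethylsilane, racemic
Conditions: TBSOTf (1.2 equiv), Et3N (1.5 equiv), CH2Cl2, −78 to −20 °C; cold aq NaHCO3; short neutral alumina column
Reagents that add atoms: tert-butyldimethylsilyl triflate, CC(C)(C)[Si](C)(C)OS(=O)(=O)C(F)(F)F
Why: Soft enolisation (O-silylation of the ketone, then removal of its only α-hydrogen by Et3N) never passes through a free enolate, so β-elimination of the naphtholate is avoided as in the routine conversion of chroman-4-ones, likewise β-aryloxy ketones, into 4-siloxy-2H-chromenes, and the aryl methyl ethers are inert to the silyl triflate where acetal-type protecting groups would be at risk.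

Step 6
Reactants: 12 glycine methyl ester hydrochloride
Product: 13 methyl diazoacetate
Conditions: NaNO2, H2SO4 (cat.), CH2Cl2/H2O, −5 °C; washed with aq NaHCO3, dried, kept as a CH2Cl2 solution, never concentrated or heated
Reagents that add atoms: sodium nitrite, [Na+].[O-]N=O
Why: Diazotisation of an α-amino ester gives the diazo compound because the ester acidifies the α-hydrogen enough for the diazonium ion to lose a proton instead of N2, and immediate extraction into CH2Cl2 shields the product from the aqueous acid.

Step 7
Reactants: 13 methyl diazoacetate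
Product: 14 methyl bromodiazoacetate
Conditions: NBS (1.1 equiv), DBU (1.4 equiv), CH2Cl2, 0 °C, minutes; cold silica plug; solution kept at or below 0 °C and used at once
Reagents that add atoms: N-bromosuccinimide, O=C1CCC(=O)N1Br
Why: Electrophilic halogenation of a diazoacetate is a known fast reaction in which DBU deprotonates the diazo carbon and NBS brominates the anion with the diazo group retained, and the cold plug removes DBU, succinimide and residual NBS that would otherwise harm 11 or the catalyst.

Step 8
Reactants: 11 tert-butyl({1-[(1,4-dimethoxynaphthalen-2-yl)oxy]-2-(3-methylbut-2-enyl)-1H-inden-3-yl}oxy)dimethylsilane; 14 methyl bromodiazoacetate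
Product: 16 methyl 1-(tert-butyldimethylsilyloxy)-4-[(1,4-dimethoxynaphthalen-2-yl)oxy]-3-(3-methylbut-2-enyl)naphthalene-2-carboxylate, via siloxy bromocyclopropane 15 (not isolated)
Conditions: Rh2(esp)2 (1 mol %; esp = α,α,α′,α′-tetramethyl-1,3-benzenedipropionate), Cs2CO3 (2 equiv), 4 Å MS, CH2Cl2, 0 °C to rt; cold solution of 14 (1.3 equiv) added slowly
Reagents that add atoms: none
Why: Rh2(esp)2 expels N2 from 14, and the electrophilic bromo(ester)carbenoid is attacked by the β-carbon of the silyl enol ether (indene C2) on the face anti to the aryloxy group, so that a [2+1] cycloaddition closes the three-membered ring of 15 with the ester exo and the bromine endo. From that geometry the siloxy lone pair drives the orbital-symmetry-allowed disrotatory cyclopropyl-to-allyl opening: bromide leaves, the former C2–C3 bond of the indene breaks, and the five-membered ring is enlarged (not cyclised) to six-membered ring A, whose new C1–C2 and C2–C3 bonds are the two cyclopropane bonds that survive (indene C3, C2 and C1 become naphthalene C1, C3 and C4). The siloxy-stabilised cation then gives up the hydrogen on the aryloxy-bearing carbon to Cs2CO3 and aromatises to 16, and an exo-bromo epimer of 15 is not lost, since the push–pull bond between the siloxy carbon and the ester carbon can open and reclose and so invert the bromo carbon. The closest known reactions are the dirhodium-catalysed halodiazoacetate cyclopropanation–ring expansion of indoles to quinoline-3-carboxylates, halocarbene-type carbon insertion into indenes to give naphthalenes, and the dihalocarbene expansion of indanone silyl enol ethers to 2-halo-1-naphthols. No lasting stereocentre is formed, the four centres of 15 vanishing on aromatisation, and the site of insertion is fixed by the position of the enol ether double bond. The carbenoid must choose the tetrasubstituted enol ether over the prenyl alkene and the dimethoxynaphthalene; the oxygen donor makes that alkene by far the most nucleophilic π-bond, and slow addition of only a small excess of 14 protects the prenyl group of the product.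

Step 9
Reactants: 16 methyl 1-(tert-butyldimethylsilyloxy)-4-[(1,4-dimethoxynaphthalen-2-yl)oxy]-3-(3-methylbut-2-enyl)naphthalene-2-carboxylate
Product: 17 methyl 1-(tert-butyldimethylsilyloxy)-4-[(1,4-dioxo-1,4-dihydronaphthalen-2-yl)oxy]-3-(3-methylbut-2-enyl)naphthalene-2-carboxylate
Conditions: (NH4)2Ce(NO3)6 (2.3 equiv), MeCN/H2O, 0 °C, 15 min
Reagents that add atoms: water, O
Why: Oxidative demethylation of a hydroquinone dimethyl ether by tetravalent cerium should be selective because the trioxygenated naphthalene is the most easily oxidised π-system, its radical cation takes up water at the two methoxy-bearing carbons and loses methanol twice, and ring A (ester-deactivated, both oxygens capped) and the prenyl alkene tolerate the short cold exposure as in many prenylquinone syntheses.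

Step 10
Reactants: 17 methyl 1-(tert-butyldimethylsilyloxy)-4-[(1,4-dioxo-1,4-dihydronaphthalen-2-yl)oxy]-3-(3-methylbut-2-enyl)naphthalene-2-carboxylate
Product: 18 rubioncolin C, methyl 4-[(1,4-dioxo-1,4-dihydronaphthalen-2-yl)oxy]-1-hydroxy-3-(3-methylbut-2-enyl)naphthalene-2-carboxylate
Conditions: HF·pyridine, THF/pyridine, 0 °C, plastic vessel
Reagents that add atoms: none
Why: Fluoride-driven cleavage of an aryl silyl ether in a buffered acidic medium frees the C1 phenol without producing a naphtholate or any hard nucleophile that could displace the aryloxy group from the vinylogous ester carbon of the quinone, and the methyl ester and prenyl group are untouched.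

**Compound list**
1 | 1-indanone | O=C1CCc2ccccc12 | starting material
2 | trans-2,3-dibromoindan-1-one (racemic, not isolated) | O=C1[C@@H](Br)[C@H](Br)c2ccccc12 | intermediate
3 | 2-bromo-1H-inden-1-one | O=C1C(Br)=Cc2ccccc12 | intermediate
4 | tributyl(3-methylbut-2-enyl)stannane | CCCC[Sn](CCCC)(CCCC)CC=C(C)C | starting material
5 | 2-(3-methylbut-2-enyl)-1H-inden-1-one | O=C1C(CC=C(C)C)=Cc2ccccc12 | intermediate
6 | 1,4-dimethoxynaphthalene | COc1ccc(OC)c2ccccc12 | starting material
7 | 2-lithio-1,4-dimethoxynaphthalene (not isolated) | [Li]c1cc(OC)c2ccccc2c1OC | intermediate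
8 | dimethyl (1,4-dimethoxynaphthalen-2-yl)boronate (not isolated) | COB(OC)c1cc(OC)c2ccccc2c1OC | intermediate
9 | 1,4-dimethoxynaphthalen-2-ol | COc1cc(O)c(OC)c2ccccc12 | intermediate
10 | trans-3-[(1,4-dimethoxynaphthalen-2-yl)oxy]-2-(3-methylbut-2-enyl)indan-1-one (racemic, one enantiomer drawn) | O=C1[C@@H](CC=C(C)C)[C@H](Oc2cc(OC)c3ccccc3c2OC)c2ccccc12 | intermediate
11 | tert-butyl({1-[(1,4-dimethoxynaphthalen-2-yl)oxy]-2-(3-methylbut-2-enyl)-1H-inden-3-yl}oxy)dimethylsilane (racemic) | CC(C)(C)[Si](C)(C)OC1=C(CC=C(C)C)C(Oc2cc(OC)c3ccccc3c2OC)c2ccccc12 | intermediate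
12 | glycine methyl ester hydrochloride | COC(=O)C[NH3+].[Cl-] | starting material
13 | methyl diazoacetate | COC(=O)C=[N+]=[N-] | intermediate
14 | methyl bromodiazoacetate | COC(=O)C(Br)=[N+]=[N-] | intermediate
15 | methyl 1-bromo-1a-(tert-butyldimethylsilyloxy)-6-[(1,4-dimethoxynaphthalen-2-yl)oxy]-6a-(3-methylbut-2-enyl)-1,1a,6,6a-tetrahydrocyclopropa[a]indene-1-carboxylate (racemic, cyclopropane anti to the aryloxy group, epimers at the bromo carbon, not isolated) | COC(=O)C1(Br)C2(CC=C(C)C)C(Oc3cc(OC)c4ccccc4c3OC)c3ccccc3C12O[Si](C)(C)C(C)(C)C | intermediate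
16 | methyl 1-(tert-butyldimethylsilyloxy)-4-[(1,4-dimethoxynaphthalen-2-yl)oxy]-3-(3-methylbut-2-enyl)naphthalene-2-carboxylate | COC(=O)c1c(CC=C(C)C)c(Oc2cc(OC)c3ccccc3c2OC)c2ccccc2c1O[Si](C)(C)C(C)(C)C | intermediate
17 | methyl 1-(tert-butyldimethylsilyloxy)-4-[(1,4-dioxo-1,4-dihydronaphthalen-2-yl)oxy]-3-(3-methylbut-2-enyl)naphthalene-2-carboxylate | COC(=O)c1c(CC=C(C)C)c(OC2=CC(=O)c3ccccc3C2=O)c2ccccc2c1O[Si](C)(C)C(C)(C)C | intermediate
18 | rubioncolin C | COC(=O)c1c(CC=C(C)C)c(OC2=CC(=O)c3ccccc3C2=O)c2ccccc2c1O | target

Total step count: 10. Longest linear sequence: 7 steps (1, 2, 4, 5, 8, 9, 10, from 1-indanone).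

**Steps most likely to fail**

Step 8. The carbenoid may attack the trisubstituted prenyl alkene, or react too slowly with the crowded tetrasubstituted enol ether, so that side-chain cyclopropanation and carbenoid dimerisation take over.
- Idea of the fallback: the side chain is carried as an allyl group, whose monosubstituted alkene is far less nucleophilic, and is turned into prenyl only after ring A exists.
- It sets out from 3. Stille coupling with allyltributylstannane under the catalyst system of step 2 should give 2-allyl-1H-inden-1-one F1.
- Oxa-Michael addition of 9 should then give trans-2-allyl-3-[(1,4-dimethoxynaphthalen-2-yl)oxy]indan-1-one F2, and TBSOTf/Et3N its tert-butyldimethylsilyl enol ether F3.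
- Treatment of F3 with 14, Rh2(esp)2 and Cs2CO3 should lead through the allyl-substituted siloxy bromocyclopropane F4 to methyl 3-allyl-1-(tert-butyldimethylsilyloxy)-4-[(1,4-dimethoxynaphthalen-2-yl)oxy]naphthalene-2-carboxylate F5.
- Olefin cross-metathesis of F5 with excess 2-methylbut-2-ene (second-generation Grubbs catalyst, CH2Cl2, 40 °C) comes back to the route at 16.

Step 4. The base may cause prototropic migration of the ring double bond of 5 into conjugation with the side-chain alkene, and the addition may reverse during reaction or work-up.
- Idea of the fallback: the enone is activated and trapped by silicon instead of being exposed to a base-mediated equilibrium.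
- It sets out from 5. Sulfoniosilylation with Me2S and TBSOTf in CH2Cl2 at −78 °C should give [3-(tert-butyldimethylsilyloxy)-2-(3-methylbut-2-enyl)-1H-inden-1-yl]dimethylsulfonium triflate F6, in which the enol ether is already in place.
- Potassium 1,4-dimethoxynaphthalen-2-olate F7 (from 9 and KHMDS in THF) then displaces dimethyl sulfide from the indenyl carbon at −78 °C.
- The route is rejoined at 11, with steps 4 and 5 bypassed.

Step 5. The amine may trigger β-elimination of the naphthol. It may also catalyse a 1,3-prototropic shift within the indene, which would move the enol ether double bond to the aryloxy side and misplace the inserted carbon.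
- Idea of the fallback: the enol ether is made under neutral conditions by 1,4-hydrosilylation of a vinylogous ester.
- It sets out from 1. Exhaustive bromination (NBS, 3.2 equiv, AIBN, PhCF3, reflux) should give 2,3-dibromo-1H-inden-1-one F8.
- Irreversible addition–elimination of 9 (K2CO3, acetone, rt) at the more electrophilic C3 should give 2-bromo-3-[(1,4-dimethoxynaphthalen-2-yl)oxy]-1H-inden-1-one F9.
- Stille coupling of the remaining C2–Br bond with 4 should give 3-[(1,4-dimethoxynaphthalen-2-yl)oxy]-2-(3-methylbut-2-enyl)-1H-inden-1-one F10.
- RhCl(PPh3)3-catalysed 1,4-hydrosilylation with t-BuMe2SiH (toluene, 50 °C) delivers hydrogen to C3 and silicon to oxygen, and the route is rejoined at 11.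

**Further compounds**
F1 | step 8 | 2-allyl-1H-inden-1-one | O=C1C(CC=C)=Cc2ccccc12
F2 | step 8 | trans-2-allyl-3-[(1,4-dimethoxynaphthalen-2-yl)oxy]indan-1-one (racemic) | O=C1[C@@H](CC=C)[C@H](Oc2cc(OC)c3ccccc3c2OC)c2ccccc12
F3 | step 8 | ({2-allyl-1-[(1,4-dimethoxynaphthalen-2-yl)oxy]-1H-inden-3-yl}oxy)(tert-butyl)dimethylsilane (racemic) | CC(C)(C)[Si](C)(C)OC1=C(CC=C)C(Oc2cc(OC)c3ccccc3c2OC)c2ccccc12
F4 | step 8 | methyl 6a-allyl-1-bromo-1a-(tert-butyldimethylsilyloxy)-6-[(1,4-dimethoxynaphthalen-2-yl)oxy]-1,1a,6,6a-tetrahydrocyclopropa[a]indene-1-carboxylate (racemic, not isolated) | COC(=O)C1(Br)C2(CC=C)C(Oc3cc(OC)c4ccccc4c3OC)c3ccccc3C12O[Si](C)(C)C(C)(C)C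
F5 | step 8 | methyl 3-allyl-1-(tert-butyldimethylsilyloxy)-4-[(1,4-dimethoxynaphthalen-2-yl)oxy]naphthalene-2-carboxylate | COC(=O)c1c(CC=C)c(Oc2cc(OC)c3ccccc3c2OC)c2ccccc2c1O[Si](C)(C)C(C)(C)C
F6 | step 4 | [3-(tert-butyldimethylsilyloxy)-2-(3-methylbut-2-enyl)-1H-inden-1-yl]dimethylsulfonium triflate (racemic) | C[S+](C)C1C(CC=C(C)C)=C(O[Si](C)(C)C(C)(C)C)c2ccccc12.[O-]S(=O)(=O)C(F)(F)F
F7 | step 4 | potassium 1,4-dimethoxynaphthalen-2-olate | COc1cc([O-])c(OC)c2ccccc12.[K+]
F8 | step 5 | 2,3-dibromo-1H-inden-1-one | O=C1C(Br)=C(Br)c2ccccc12
F9 | step 5 | 2-bromo-3-[(1,4-dimethoxynaphthalen-2-yl)oxy]-1H-inden-1-one | O=C1C(Br)=C(Oc2cc(OC)c3ccccc3c2OC)c2ccccc12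
F10 | step 5 | 3-[(1,4-dimethoxynaphthalen-2-yl)oxy]-2-(3-methylbut-2-enyl)-1H-inden-1-one | O=C1C(CC=C(C)C)=C(Oc2cc(OC)c3ccccc3c2OC)c2ccccc12
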